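- The flask cannot carry its whole charge of starting complex to complex with two exchanged. That takes 0.800 M of incoming ligand, more than the 0.600 M charged, so incoming ligand is the limiting reagent and the ceiling is 75.0%.

- Thursday's: starting complex 0.40 M; incoming ligand 0.60 M; capture agent 0.12 M; the very flask that is asked about, followed so far
- flask: starting complex 0.40 M; incoming ligand 0.600 M; capture agent 0.120 M; time 30 min

Thursday's run (percent of the starting complex charged)

| time / min | complex with two exchanged / % |
|---|---|
| 2.50 | 23.0 |
| 4.00 | 22.4 |
| 6.00 | 19.9 |
| 8.00 | 19.2 |
| 12.0 | 16.9 |
| 20.0 | 14.1 |
| 30.0 | 11.8 |

(scatter of a reading: 0.5 percentage points)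

- additions leave the volume as it is
- the numbers in the tables scatter with a standard deviation of 0.5 percentage points

- west: at 30 min add incoming ligand, 100% of the amount charged, then wait 10 min
- south-east: change nothing and wait 10 min more
- south-west: at 30 min take out 90% of the leaving ligand then present, then wait 10 min
- south: at 30 min add starting complex, 50.0% of the amount charged, then wait 10 min

1. complex with two exchanged, in percent of the starting complex first charged, at 30 min
2. the remedy with the largest gain of complex with two exchanged, or "none" below 2 percentage points (west / south-east / south-west / south / none)
3. complex with two exchanged present, in percent of the starting complex first charged, after west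
4. complex with two exchanged present, in percent of the starting complex first charged, after south

- First instants: Thursday's run, this very flask, already reads 23.0% at 2.50 min, so the first exchanges are quick against the sampling.
- Each exchange swaps one incoming ligand for one leaving ligand, so in the closed flask their sum stays 0.600 M.
- My reckoning takes one exchange per complex on average. The ligand ratio, [incoming ligand] over [leaving ligand], then stands at 0.500.
- Middle and end: the readings sink, by 2.3 points over the last 10.0 min, to 11.8% at 30.0 min, with a scatter of 0.5 points. Something slow is draining the product, and waiting promises no gain.
- First round for the remedies: west lifts the ratio to 2.00, and south-west to 5.00, which looks better.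
- Second round: the answer goes back in. Suppose the climb of one more exchange pays 0.100 M from incoming to leaving ligand, which is a quarter of the first charge of starting complex.
- West then stands at 1.40, south-west at 0.714, and south at 0.200. The order flips, because south-west keeps a ligand sum of 0.240 M against 1.20 M for west.
- So my reckoning picks west, with south-west behind it and south falling.
- The forecast says 11.9% (11.4% to 12.4%) and west, with 19% (14% to 25%) after west and 9% (6.5% to 11%) after south. On south-west it reasons: “Removing leaving ligand only stops the back reaction”.
- The flask gives 11.7% and west, with 21.8% after west and 10.3% after south. West gains 10 points, more than the 4.5 points of south-west.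

    starting complex + incoming ligand ⇌ leaving ligand + complex with one exchanged (K = 2.50, k = 0.300 M⁻¹ s⁻¹)
    complex with one exchanged + incoming ligand ⇌ leaving ligand + complex with two exchanged (K = 1.30, k = 0.130 M⁻¹ s⁻¹)
    complex with two exchanged + incoming ligand ⇌ leaving ligand + complex with three exchanged (K = 0.220, k = 0.0970 M⁻¹ s⁻¹)
    complex with one exchanged + capture agent → trapped intermediate (k = 0.00480 M⁻¹ s⁻¹)
    complex with two exchanged ⇌ isomer of the product (K = 2.40, k = 0.00100 s⁻¹)

- The simulated ligand ratio of this flask is 0.482 at 3.00 min and 0.381 at 30.0 min.
- For the neighbour charged with 0.16 M of starting complex, the same reckoning gives a ratio of 2.75 in the first round, against 0.500 for this flask, and 2.00 in the second.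
- Its simulated ratio is 1.25, and it holds 21.6% of complex with two exchanged at 30.0 min.

The runs are simulated from invented constants; noise was put on by code.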